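**Structural features**

The target is an (E)-stilbene triphenol: ring B (C1–C6) is a resorcinol with hydroxyls on C3 and C5, joined at C1 through the olefin C7=C8 to C1′ of ring A (C1′–C6′), which carries a hydroxyl on C4′ and a geranyl chain (C1″–C10″) on C3′, ortho to that hydroxyl and meta to the olefin. There is no stereogenic centre; the stereochemical content is the E geometry of C7=C8 and of the trisubstituted chain olefin C2″=C3″. The chain olefins next to a free ortho phenol cyclise to chromans under protic or Lewis acids and are attacked by electrophilic oxidants and halogens, the stilbene isomerises in light, and the triphenol is air-sensitive in strong base. This rules out an end-game of ether cleavage with boron or aluminium halides and makes every phenol protecting group costly. The real difficulty is the bond C3′–C1″: made by alkylating an arene, it needs control of C- against O-alkylation, of ortho regiochemistry, of SN2 against SN2′ attack, and of the 2″E geometry. The key step exploits that C5′–C4′(O)–C3′–C1″ of ring A is the methyl–carbonyl–methylene–chain sequence of (E)-geranylacetone, and that C2′, C1′, C6′ and C8 are a triformylmethane unit with three equivalent arms. Ring A can therefore be closed around a C3′–C1″ bond made at an aliphatic carbon, and ring B with C7 is bought as 3,5-dihydroxyphenylacetic acid.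

**Logic of the disconnections**

13 to 9 and 10. The cut is the olefin C7=C8, with C7 carried in 10 as a methylene that still bears a carboxyl group. Cutting here leaves both halves with all their phenols free, and the carboxyl is a traceless activating group that leaves as CO2. A C24 triphenol becomes a C17 aldehyde and a purchased C8 acid, with no protecting group. The forward step must condense and decarboxylate in a basic medium, give the E olefin, and leave the chain olefins alone.

9 to 5 and 6. The cuts are the ring A bonds C2′–C3′ and C5′–C6′, with the C8 formyl group returned to an iminium carbon. In one sentence: ring A of 13 is not bought but closed by a [3+3] condensation of the two α-carbons of 5 with two arms of 6. After the cut, C4′ is the carbonyl carbon of 5, C3′ and C5′ are its α-carbons, and C1″ already sits on C3′; C2′, C1′, C6′ and C8 are the four carbons of 6. Ring A disappears and its substitution pattern (chain ortho to oxygen, formyl para) is fixed by constitution. The forward step requires both α-carbons of 5 to condense with one molecule of 6, ring closure through carbon to outrun intermolecular condensation and amine return, and the third arm to hydrolyse to the aldehyde.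

5 to 1 and 2. The cut is C3–C4 of 5 (C3′–C1″ of the target), after an ester is added back at C3. At this stage C3 is the α-carbon of a β-keto ester, a reliable carbon nucleophile for a primary allylic bromide, and both chain olefins are bought in 2. Two bulk chemicals result. The forward step must give mono-C-alkylation by direct displacement without allylic transposition, then remove the ester without isomerising or hydrating the olefins.

**Other disconnections considered**

Alternative 1: This is the first route that comes to mind. The cut is C7=C8 by Horner–Wadsworth–Emmons olefination of 4-(tert-butyldimethylsilyloxy)-3-geranylbenzaldehyde A1 with diethyl 3,5-bis(tert-butyldimethylsilyloxy)benzylphosphonate A2, followed by fluoride desilylation. The chosen plan is preferred on three grounds. A1 needs C3′–C1″ made on an arene (aryl-metal plus 2, with the SN2/SN2′ question and a protected phenol). The phosphonate carbanion forces all three phenols to be masked, and only fluoride-labile groups are safe to remove. The count would be roughly three times that of the chosen route.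

Alternative 2: Ring B is built last in polyketide fashion. Methyl (E)-3-[4-(tert-butyldimethylsilyloxy)-3-geranylphenyl]prop-2-enoate A3 would acylate the trianion of methyl 3,5-dioxohexanoate to give triketo ester A4. Intramolecular aldol condensation of C2 of A4 onto its C7 carbonyl would close ring B as resorcylate A5, and saponification with decarboxylation would give 13. This constructs the ring that is cheap to buy and leaves the hard bond C3′–C1″ to arene alkylation. A4 also has competing closure modes (Claisen closure onto the ester, lactonisation to a pyranone, conjugate addition into the enone), the hindered ester of A5 needs hot alkali, and the route is about twice as long.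

Alternative 3: C7=C8 is made by Ramberg–Bäcklund contraction of sulfone A6, in which the two benzylic carbons are joined through SO2 (α-halogenation, episulfone, loss of SO2). This union of two like-polarity carbons is attractive, but the halogenating or carbene-generating conditions and any sulfide oxidation threaten C2″=C3″ and C6″=C7″. The olefin geometry is not secured by the mechanism, three silyl groups are still needed, and ring A must again be alkylated as an arene.

Key step: step 2

Assumption: 6 is taken as a purchasable triformylmethane equivalent, and commercial 2 as the E isomer, which fixes C2″=C3″ for the whole route.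

Throughout, geranyl means (2E)-3,7-dimethylocta-2,6-dien-1-yl.

Step 1
Reactants: 1 ethyl acetoacetate; 2 geranyl bromide [(2E)-1-bromo-3,7-dimethylocta-2,6-diene]
Product: 5 (5E)-6,10-dimethylundeca-5,9-dien-2-one (geranylacetone), via ethyl 2-geranylacetoacetate 3 (not isolated), via 2-geranylacetoacetic acid 4 (not isolated)
Conditions: NaH, THF, 0 °C to rt (1 in excess); then 2 M aq. NaOH, MeOH, 50 °C; then AcOH to pH 5, 60 °C
Reagents that add atoms: none
Why: Acetoacetic ester synthesis: the sodium enolate of β-keto ester 1 displaces bromide from the primary allylic carbon of 2 by SN2, which makes the future C3′–C1″ bond at an aliphatic carbon where C-alkylation is the normal course and leaves the E olefin of 2 untouched. Saponification of 3 and decarboxylation of β-keto acid 4 at pH 5 give 5 without acid strong enough to cyclise or isomerise the chain.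

Step 2
Reactants: 5 geranylacetone; 6 2-[(dimethylamino)methylene]-1,3-bis(dimethyliminio)propane bis(tetrafluoroborate)
Product: 9 4-hydroxy-3-geranylbenzaldehyde, via enone trimethinium cation 7 (not isolated), via quinoid aminomethylene dienone 8 (not isolated)
Conditions: KOt-Bu (2.2 equiv), THF–DMF, −20 to 40 °C, slow addition of the enolate to 6, N2 purge; then AcOH–NaOAc buffer (pH 5), H2O, 25 °C
Reagents that add atoms: water, O
Why: This is the base-mediated [3+3] benzannulation in which the two α-carbons of a ketone condense with the two ends of a three-carbon unit at the malonaldehyde oxidation level (2-substituted malonaldehydes, vinamidinium salts) to give a 4-substituted phenol, used here on a methyl alkyl ketone. The potassium enolate of 5 adds to one of the three equivalent methine carbons of dication 6 and E1cB loss of Me2NH gives 7. Enolisation at the remaining α-carbon and attack on a second iminium methine closes ring A in a 6-(enolendo)-exo-trig Mannich-type step (equivalently a 6π electrocyclisation of the trienolate), and loss of a second Me2NH aromatises the ring to the quinoid vinylogous amide 8, whose aminomethylene carbon is hydrolysed at pH 5 to the formyl group of 9. The new bonds are C2′–C3′ and C5′–C6′; no stereocentre is created and the chain olefins take no part, so the 2″E geometry is carried through. Regiochemistry is fixed by constitution: the carbonyl carbon of 5 can only become C4′, its chain-bearing α-carbon C3′ and its methyl carbon C5′, and since the three arms of 6 are equivalent the same arene results whichever α-carbon reacts first. The selectivity that is needed is ring closure through carbon ahead of a second intermolecular condensation and ahead of the aniline pathway in which liberated Me2NH condenses with the ketone carbonyl; slow addition of the enolate to 6, the cationic and therefore strongly electrophilic character of 7, and an aprotic basic medium purged of Me2NH favour it. The push-pull character of 7 lowers the barrier to rotation about its enone double bond, so the cisoid geometry required for closure is accessible; O-cyclisation of the enolate is a reversible detour that reopens to the same chain.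

Step 3
Reactants: 9 4-hydroxy-3-geranylbenzaldehyde; 10 3,5-dihydroxyphenylacetic acid
Product: 13 5-[(E)-2-(4-hydroxy-3-geranylphenyl)ethenyl]benzene-1,3-diol (the target), via α-arylcinnamic acid 11 (not isolated), via para-quinone methide acid 12 (not isolated)
Conditions: piperidine (1.5 equiv), 1-methylimidazole, PEG-400, 150 °C, sealed tube, Ar, dark
Reagents that add atoms: none
Why: Amine-promoted Perkin-type (Knoevenagel) condensation of a 4-hydroxybenzaldehyde with an arylacetic acid gives α-arylcinnamic acid 11, which tautomerises to para-quinone methide 12 and loses CO2, the decarboxylation mode known from the Knoevenagel–Doebner route to 4-vinylphenols. C7=C8 is formed E because the two aryl groups are anti in the decarboxylating conformer of 12 and the E stilbene is also the thermodynamic isomer. The basic, non-oxidising medium tolerates the three free phenols and the acid-labile chain, so no protecting group is needed.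

**Compound list**

1 | ethyl acetoacetate (ethyl 3-oxobutanoate) | CCOC(=O)CC(C)=O | starting material
2 | geranyl bromide [(2E)-1-bromo-3,7-dimethylocta-2,6-diene] | CC(C)=CCC/C(C)=C/CBr | starting material
3 | ethyl (4E)-2-acetyl-5,9-dimethyldeca-4,8-dienoate (ethyl 2-geranylacetoacetate, racemic) | CC(C)=CCC/C(C)=C/CC(C(C)=O)C(=O)OCC | intermediate
4 | (4E)-2-acetyl-5,9-dimethyldeca-4,8-dienoic acid (2-geranylacetoacetic acid, racemic) | CC(C)=CCC/C(C)=C/CC(C(C)=O)C(=O)O | intermediate
5 | (5E)-6,10-dimethylundeca-5,9-dien-2-one (geranylacetone) | CC(C)=CCC/C(C)=C/CCC(C)=O | intermediate
6 | 2-[(dimethylamino)methylene]-1,3-bis(dimethyliminio)propane bis(tetrafluoroborate) | CN(C)C=C(C=[N+](C)C)C=[N+](C)C.F[B-](F)(F)F.F[B-](F)(F)F | starting material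
7 | 1,3-bis(dimethylamino)-2-[(1E,6E)-7,11-dimethyl-3-oxododeca-1,6,10-trien-1-yl]trimethinium tetrafluoroborate (open-chain mono-condensation product, drawn for first attack through the methyl carbon of 5) | CC(C)=CCC/C(C)=C/CCC(=O)/C=C/C(=CN(C)C)C=[N+](C)C.F[B-](F)(F)F | intermediate
8 | 4-[(dimethylamino)methylidene]-2-[(2E)-3,7-dimethylocta-2,6-dien-1-yl]cyclohexa-2,5-dien-1-one (exocyclic geometry undefined, delocalised) | CC(C)=CCC/C(C)=C/CC1=CC(=CN(C)C)C=CC1=O | intermediate
9 | 4-hydroxy-3-[(2E)-3,7-dimethylocta-2,6-dien-1-yl]benzaldehyde | CC(C)=CCC/C(C)=C/Cc1cc(C=O)ccc1O | intermediate
10 | 3,5-dihydroxyphenylacetic acid | OC(=O)Cc1cc(O)cc(O)c1 | starting material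
11 | (2E)-2-(3,5-dihydroxyphenyl)-3-{4-hydroxy-3-[(2E)-3,7-dimethylocta-2,6-dien-1-yl]phenyl}prop-2-enoic acid | CC(C)=CCC/C(C)=C/Cc1cc(/C=C(/C(=O)O)c2cc(O)cc(O)c2)ccc1O | intermediate
12 | 2-(3,5-dihydroxyphenyl)-3-{3-[(2E)-3,7-dimethylocta-2,6-dien-1-yl]-4-oxocyclohexa-2,5-dien-1-ylidene}propanoic acid (racemic at C2, para-quinone methide tautomer of 11) | CC(C)=CCC/C(C)=C/CC1=CC(=CC(C(=O)O)c2cc(O)cc(O)c2)C=CC1=O | intermediate
13 | 5-[(E)-2-{4-hydroxy-3-[(2E)-3,7-dimethylocta-2,6-dien-1-yl]phenyl}ethenyl]benzene-1,3-diol | CC(C)=CCC/C(C)=C/Cc1cc(/C=C/c2cc(O)cc(O)c2)ccc1O | target

**Step count and risks**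

Total step count: 3. Longest linear sequence: 3 steps (2 to 5 to 9 to 13); 1, 6 and 10 are bought.

Step 2 (key step). Three processes are most likely to go wrong. First, intermolecular condensation of the open-chain intermediate with a second enolate may compete with ring closure and lead to oligomers, because 6 carries three electrophilic arms and is a more electrophilic partner than the mono-cationic or anionic three-carbon units usually used. Second, the closure may be diverted to the nitrogen-retaining aromatisation (aniline formation) if liberated dimethylamine condenses with the ketone carbonyl first. Third, the base may move the C2″=C3″ double bond into conjugation with the new arene. Fallback, setting out from 2: sodium 4-bromophenoxide (from commercial 4-bromophenol and NaH) suspended in toluene is C-alkylated at the ortho carbon by 2 to give 4-bromo-2-geranylphenol F1. Treatment of F1 with n-BuLi (3 equiv) in THF at −78 °C (phenoxide formation, then bromine–lithium exchange) and quenching with DMF returns to 9. This gives up ring construction for arene alkylation and is known chemistry.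

Step 3. The sequence may stall at the condensation stage without decarboxylation, 10 may decarboxylate before it condenses, piperidine may add to the quinone methide, and the hot phenolate mixture may oxidise or oligomerise. Fallback, setting out from 9: Wittig methylenation (Ph3PCH3Br, excess KOt-Bu, THF, 0 °C to rt) gives 4-ethenyl-2-geranylphenol F2. Heck coupling of F2 with commercial 5-iodoresorcinol (Pd(OAc)2, P(o-tol)3, Et3N, DMF, 90 °C) returns to 13, with the E geometry set by syn insertion and syn β-hydride elimination.

Step 1. Double alkylation of the β-keto ester, O-alkylation, and attack at C3 of the allylic system of 2 (allylic transposition to a branched chain) may occur, and ionisation of 2 may erode the E geometry. Fallback, setting out from 2: acetone N,N-dimethylhydrazone is lithiated with LiN(i-Pr)2 in THF at −78 °C and mono-alkylated by 2 to give geranylacetone N,N-dimethylhydrazone F3. Hydrolysis of F3 with CuCl2 in aqueous THF buffered at pH 7 returns to 5, avoiding both the second alkylation and the decarboxylation.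

**Further compounds**

F1 | step 2 | 4-bromo-2-[(2E)-3,7-dimethylocta-2,6-dien-1-yl]phenol | CC(C)=CCC/C(C)=C/Cc1cc(Br)ccc1O
F2 | step 3 | 4-ethenyl-2-[(2E)-3,7-dimethylocta-2,6-dien-1-yl]phenol | CC(C)=CCC/C(C)=C/Cc1cc(C=C)ccc1O
F3 | step 1 | (5E)-6,10-dimethylundeca-5,9-dien-2-one N,N-dimethylhydrazone | CC(C)=CCC/C(C)=C/CCC(C)=NN(C)C
A1 | alternative 1 | 4-(tert-butyldimethylsilyloxy)-3-[(2E)-3,7-dimethylocta-2,6-dien-1-yl]benzaldehyde | CC(C)=CCC/C(C)=C/Cc1cc(C=O)ccc1O[Si](C)(C)C(C)(C)C
A2 | alternative 1 | diethyl 3,5-bis(tert-butyldimethylsilyloxy)benzylphosphonate | CCOP(=O)(Cc1cc(O[Si](C)(C)C(C)(C)C)cc(O[Si](C)(C)C(C)(C)C)c1)OCC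
A3 | alternative 2 | methyl (2E)-3-{4-(tert-butyldimethylsilyloxy)-3-[(2E)-3,7-dimethylocta-2,6-dien-1-yl]phenyl}prop-2-enoate | CC(C)=CCC/C(C)=C/Cc1cc(/C=C/C(=O)OC)ccc1O[Si](C)(C)C(C)(C)C
A4 | alternative 2 | methyl (8E)-9-{4-(tert-butyldimethylsilyloxy)-3-[(2E)-3,7-dimethylocta-2,6-dien-1-yl]phenyl}-3,5,7-trioxonon-8-enoate | CC(C)=CCC/C(C)=C/Cc1cc(/C=C/C(=O)CC(=O)CC(=O)CC(=O)OC)ccc1O[Si](C)(C)C(C)(C)C
A5 | alternative 2 | methyl 2,4-dihydroxy-6-[(E)-2-{4-hydroxy-3-[(2E)-3,7-dimethylocta-2,6-dien-1-yl]phenyl}ethenyl]benzoate | CC(C)=CCC/C(C)=C/Cc1cc(/C=C/c2cc(O)cc(O)c2C(=O)OC)ccc1O
A6 | alternative 3 | 3,5-bis(tert-butyldimethylsilyloxy)benzyl 4-(tert-butyldimethylsilyloxy)-3-[(2E)-3,7-dimethylocta-2,6-dien-1-yl]benzyl sulfone | CC(C)=CCC/C(C)=C/Cc1cc(CS(=O)(=O)Cc2cc(O[Si](C)(C)C(C)(C)C)cc(O[Si](C)(C)C(C)(C)C)c2)ccc1O[Si](C)(C)C(C)(C)C
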